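A direct plan would build ring A from acyclic pieces (Michael/aldol annulation, dehydration, dehydrogenation) to give the salicylate A1, methyl 2-hydroxy-3-methoxybenzoate. It would then saponify, brominate and bromodecarboxylate A1 to the phenol A2, 2,4-dibromo-6-methoxyphenol. SNAr of A2 on the fluoroarene A3, 2-bromo-1-fluoro-4-nitrobenzene, would give the nitro ether A4; reduction to the aniline A5 and a Sandmeyer reaction would finish. Its weakest parts would be:
(a) the ring construction leading to A1, which would spend four operations, with an aldol closure that sets three stereocentres at random only to erase them, on a guaiacol ring that can be bought;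
(b) the bromodecarboxylation, which would expel a carboxyl group carried only as a placeholder, under conditions prone to over-bromination;
(c) the nitro-to-bromine exchange on the finished ether, where a diazonium salt in hot HBr would risk hydrodediazoniation and ether cleavage on the most precious material.

**Plan of the new route.** The retrosynthesis cuts ring B itself, at C1'–C2' and C5'–C6', so that no aryl–oxygen bond is ever made. Ring A is bought whole as phenol 1; its oxygen is vinylated and the vinyl ether is taken to the ethynyl ether 5. Ring B arises last, in one operation, from 5 and 3,5-dibromo-2H-pyran-2-one (7). The enabling feature is that on ring B the bromines on C2' and C4' flank H-3', and the ether oxygen on C1' is followed by H on C6' and C5'. This is C3(Br)–C4(H)–C5(Br)–C6(H) of 7 closed by ArO–C≡C–H once the O1–C2 bridge leaves as CO2. No ring passes through stereogenic intermediates, no placeholder carboxyl is needed, and all four bromines are bought or arrive with the pyrone, so nothing is exchanged on the finished ether.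

Key step: step 5

Remark: 1 and coumalic acid (6) are taken as catalogue compounds; the ynol ether 5 is assumed too labile to store and is used at once.

Step 1
Reactants: 1 2,4-dibromo-6-methoxyphenol
Product: 2 1,5-dibromo-2-(ethenyloxy)-3-methoxybenzene
Conditions: Cu(OAc)2 (1.0 equiv), 2,4,6-trivinylcyclotriboroxane–pyridine complex (0.7 equiv), pyridine (10 equiv), CH2Cl2, rt, air, 24 h
Reagents that add atoms: 2,4,6-trivinylcyclotriboroxane–pyridine complex, C=CB1OB(C=C)OB(C=C)O1.c1ccncc1
Why: In this Chan–Lam-type oxidative O-vinylation the vinyl group should pass from boron to copper and be joined to the aryloxide by reductive elimination at room temperature, conditions under which aryl bromides are not touched.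

Step 2
Reactants: 2 1,5-dibromo-2-(ethenyloxy)-3-methoxybenzene
Product: 4 1,5-dibromo-2-{[(Z)-2-bromoethenyl]oxy}-3-methoxybenzene, via 1,2-dibromoethyl ether 3 (not isolated)
Conditions: Br2 (1.0 equiv), CH2Cl2, −78 °C, 15 min; then DBU (1.5 equiv), −78 °C → rt, 3 h
Reagents that add atoms: bromine, BrBr
Why: Electrophilic addition of Br2 to the enol ether double bond should far outpace substitution on the deactivated dibromoarene, and E2 loss of HBr from the α-bromo ether 3 (whose single stereocentre forms as a racemate and disappears again) should give mainly the (Z)-β-bromo enol ether, the minor (E)-isomer being carried on because both lead to 5.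

Step 3
Reactants: 4 1,5-dibromo-2-{[(Z)-2-bromoethenyl]oxy}-3-methoxybenzene
Product: 5 1,5-dibromo-2-(ethynyloxy)-3-methoxybenzene
Conditions: KOtBu (2.2 equiv), 18-crown-6 (0.1 equiv), THF, −40 → 0 °C, 1 h; aq NH4Cl at −20 °C; short silica pad, used at once
Reagents that add atoms: none
Why: In the (Z)-isomer the vinylic hydrogen on the oxygen-bearing carbon is anti-periplanar to bromine, so E2 dehydrobromination by tert-butoxide should proceed below 0 °C (the (E)-isomer following more slowly through the α-bromovinyl anion, a Fritsch–Buttenberg–Wiechell-type shift), and a potassium alkoxide, unlike the alkyllithium reagents usual for ynol ethers, cannot exchange the aryl bromides.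

Step 4
Reactants: 6 coumalic acid (2-oxo-2H-pyran-5-carboxylic acid)
Product: 7 3,5-dibromo-2H-pyran-2-one
Conditions: NBS (2.5 equiv), LiOAc (0.2 equiv), MeCN/H2O 9:1, rt, 24 h
Reagents that add atoms: N-bromosuccinimide, O=C1CCC(=O)N1Br
Why: Hunsdiecker-type bromodecarboxylation of the unsaturated acid at C5 with NBS and catalytic acetate should be accompanied by electrophilic bromination at C3, the nucleophilic position next to the lactone carbonyl.

Step 5
Reactants: 5 1,5-dibromo-2-(ethynyloxy)-3-methoxybenzene; 7 3,5-dibromo-2H-pyran-2-one
Product: 9 1,5-dibromo-2-(2,4-dibromophenoxy)-3-methoxybenzene (achiral), via bridged lactone 8 (not isolated)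
Conditions: 7 (1.0 equiv), 5 (1.3 equiv, added over 2 h), BHT (5 mol %), toluene, 100 °C, sealed tube, 16 h
Reagents that add atoms: none
Why: The electron-poor pyrone diene (C3 to C6) should undergo a Diels–Alder reaction with the electron-rich ynol ether, and the bridged lactone 8 should then lose CO2 by an irreversible retro-Diels–Alder reaction that delivers ring B already aromatic; the closest known reaction type is the pyrone–alkyne cycloaddition/decarboxylation route to benzenes. Ring B closes by an intermolecular [4+2] cycloaddition that forms C1'–C2' and C5'–C6', after which the O1–C2 lactone bridge leaves. The one selectivity needed is the orientation: the terminal alkyne carbon, which carries the large HOMO coefficient, must bond to pyrone C6, the electrophilic terminus remote from the carbonyl, so that the oxygen-bearing carbon bonds to the brominated C3. This is the polarity-matched orientation, the one expected from the addition of enol ethers to 3-bromo- and 3,5-dibromo-2-pyrones, and it places the ether oxygen ortho to one bromine and para to the other. The two bridgehead stereocentres of 8 are racemic and vanish on aromatisation, so no stereocentre has to be controlled. The four C–Br bonds and the methyl ether should be inert under these neutral, metal-free thermal conditions.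

**Compound list**
1 | 2,4-dibromo-6-methoxyphenol | COc1cc(Br)cc(Br)c1O | starting material
2 | 1,5-dibromo-2-(ethenyloxy)-3-methoxybenzene | COc1cc(Br)cc(Br)c1OC=C | intermediate
3 | 1,5-dibromo-2-(1,2-dibromoethoxy)-3-methoxybenzene (racemic) | COc1cc(Br)cc(Br)c1OC(Br)CBr | intermediate
4 | 1,5-dibromo-2-{[(Z)-2-bromoethenyl]oxy}-3-methoxybenzene (minor (E)-isomer carried along) | COc1cc(Br)cc(Br)c1O/C=C\Br | intermediate
5 | 1,5-dibromo-2-(ethynyloxy)-3-methoxybenzene | COc1cc(Br)cc(Br)c1OC#C | intermediate
6 | coumalic acid (2-oxo-2H-pyran-5-carboxylic acid) | O=C(O)C1=COC(=O)C=C1 | starting material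
7 | 3,5-dibromo-2H-pyran-2-one | O=C1OC=C(Br)C=C1Br | intermediate
8 | 4,7-dibromo-5-(2,4-dibromo-6-methoxyphenoxy)-2-oxabicyclo[2.2.2]octa-5,7-dien-3-one (racemic) | O=C1OC2C=C(Oc3c(OC)cc(Br)cc3Br)C1(Br)C=C2Br | intermediate
9 | 1,5-dibromo-2-(2,4-dibromophenoxy)-3-methoxybenzene (achiral) | COc1cc(Br)cc(Br)c1Oc1ccc(Br)cc1Br | target

**Total step count:** 5. **Longest linear sequence:** 4 (steps 1, 2, 3, 5).

**Steps most likely to fail**

Step 5. The cycloaddition could take the reverse orientation in part, or thermal oligomerisation of the ynol ether could outrun it. The fallback abandons ring construction and arylates the phenol oxygen with an aryl group on trivalent iodine. It sets out from 1: its sodium salt (NaOH, water/dioxane, 80 °C) would be treated with bis(2,4-dibromophenyl)iodonium chloride F1, itself prepared from 1,3-dibromobenzene and (IO)2SO4 in H2SO4 followed by NaCl. Ligand coupling on iodine would give the ether directly, with 2,4-dibromo-1-iodobenzene as co-product, and the symmetrical salt leaves no question of which aryl group is transferred. The route is rejoined at 9.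

Step 3. tert-Butoxide could add to the ynol ether, syn-elimination of the (E)-isomer could stall, or the product could be lost on isolation. The fallback avoids the free ynol ether and lets the bromovinyl ether serve as the alkyne equivalent. It sets out from 4: heating with 7 (toluene, 120–140 °C, sealed tube) would give, in the same polarity-matched orientation, the bridged lactone 4,6,7-tribromo-5-(2,4-dibromo-6-methoxyphenoxy)-2-oxabicyclo[2.2.2]oct-7-en-3-one F2. This would lose CO2 to the cyclohexadiene 1,5-dibromo-3-methoxy-2-[(2,4,6-tribromocyclohexa-2,4-dien-1-yl)oxy]benzene F3, and DBU at rt would then remove HBr. The process to watch is loss of the phenol instead of HBr, which bromide as the better leaving group should disfavour. The route is rejoined at 9.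

Step 1. Transfer of the vinyl group on copper to the di-ortho-substituted, weakly nucleophilic phenoxide could be slow. The fallback makes the vinyl ether by alkylation and elimination without any metal. It sets out from 1: 1,2-dibromoethane (5 equiv), K2CO3, MeCN, reflux would give 1,5-dibromo-2-(2-bromoethoxy)-3-methoxybenzene F4, and KOtBu in THF at 0 °C would eliminate HBr. The route is rejoined at 2.

**Further compounds**
F1 | step 5 | bis(2,4-dibromophenyl)iodonium chloride | Brc1ccc([I+]c2ccc(Br)cc2Br)c(Br)c1.[Cl-]
F2 | step 3 | 4,6,7-tribromo-5-(2,4-dibromo-6-methoxyphenoxy)-2-oxabicyclo[2.2.2]oct-7-en-3-one (racemic diastereomer mixture) | O=C1OC2C(Br)C(Oc3c(OC)cc(Br)cc3Br)C1(Br)C=C2Br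
F3 | step 3 | 1,5-dibromo-3-methoxy-2-[(2,4,6-tribromocyclohexa-2,4-dien-1-yl)oxy]benzene (racemic diastereomer mixture) | COc1cc(Br)cc(Br)c1OC1C(Br)C=C(Br)C=C1Br
F4 | step 1 | 1,5-dibromo-2-(2-bromoethoxy)-3-methoxybenzene | COc1cc(Br)cc(Br)c1OCCBr
A1 | direct plan | methyl 2-hydroxy-3-methoxybenzoate | COc1cccc(C(=O)OC)c1O
A2 | direct plan | 2,4-dibromo-6-methoxyphenol | COc1cc(Br)cc(Br)c1O
A3 | direct plan | 2-bromo-1-fluoro-4-nitrobenzene | O=[N+]([O-])c1ccc(F)c(Br)c1
A4 | direct plan | 1,5-dibromo-2-(2-bromo-4-nitrophenoxy)-3-methoxybenzene | COc1cc(Br)cc(Br)c1Oc1ccc([N+](=O)[O-])cc1Br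
A5 | direct plan | 3-bromo-4-(2,4-dibromo-6-methoxyphenoxy)aniline | COc1cc(Br)cc(Br)c1Oc1ccc(N)cc1Br
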